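The route rests on cutting the bond between C2 of the pentyl-bearing 4-pyranone ring (the carbon flanked by ring O1 and C3) and the adjacent CH(CH3) carbon. Because that stereocentre lies between pyranone C2 and the ketone carbon, it is carried as an exocyclic methylene next to a carbinol. The key step, a Stille coupling, joins the 2-stannyl pyranone (an acyl-anion equivalent of the cyclised triketide) to a 2-bromoallylic silyl ether that already holds the complete ethyl pyranone and its CH(CH3) centre. The hydroxyl then steers hydrogenation of the methylene and is oxidised last to the ketone.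

Key step: step 11

Remark: the ketone is kept at the alcohol level until the last step because both stereocentres are α to it and bonded to a pyranone C2 (readily enolised); 4-methylheptane-3,5-dione is taken as a catalogue compound.

Step 1
Reactants: 1 ethyl 2-methyl-3-oxopentanoate, 2 methyl hexanoate
Product: 4 ethyl 2,4-dimethyl-3,5-dioxodecanoate, via dilithium dianion of ethyl 2-methyl-3-oxopentanoate 3 (not isolated)
Conditions: LDA (2 equiv per 1), THF, −78 → 0 °C; then 2 (0.5 equiv), 0 °C → rt; aq. NH4Cl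
Reagents that add atoms: none
Why: γ-Acylation of a β-keto ester dianion (Claisen condensation) should occur at the more basic C4 carbanion, the second equivalent of dianion taking up the acidic proton of the tricarbonyl product.

Step 2
Reactants: 4 ethyl 2,4-dimethyl-3,5-dioxodecanoate
Product: 5 4-hydroxy-3,5-dimethyl-6-pentyl-2H-pyran-2-one
Conditions: DBU, toluene, 80 °C; aq. HCl
Reagents that add atoms: none
Why: Base-promoted lactonisation of a 3,5-diketo ester (enolate O-acylation with loss of ethoxide) is the standard closure of triketide esters to 4-hydroxy-2-pyranones.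

Step 3
Reactants: 5 4-hydroxy-3,5-dimethyl-6-pentyl-2H-pyran-2-one
Product: 6 2-methoxy-3,5-dimethyl-6-pentyl-4H-pyran-4-one
Conditions: MeOTf, CH2Cl2, 0 °C → rt; aq. NaHCO3
Reagents that add atoms: methyl trifluoromethanesulfonate, COS(=O)(=O)C(F)(F)F
Why: Hard O-alkylation of the neutral pyranone should take place at the lactone carbonyl oxygen and, after loss of the 4-OH proton, leave the 2-methoxy-4-pyranone isomer, the known outcome for 3,5-dialkyl-4-hydroxy-2-pyranones under base-free conditions (the minor 4-methoxy-2-pyranone would be removed by chromatography).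

Step 4
Reactants: 6 2-methoxy-3,5-dimethyl-6-pentyl-4H-pyran-4-one
Product: 7 3,5-dimethyl-6-pentyl-2-(tributylstannyl)-4H-pyran-4-one
Conditions: Bu3SnH, LDA, THF, 0 °C; then 6, −78 → −20 °C; aq. NH4Cl
Reagents that add atoms: tributylstannyllithium, [Li][Sn](CCCC)(CCCC)CCCC (made in the flask from tributyltin hydride, CCCC[SnH](CCCC)CCCC, and LDA)
Why: Conjugate addition–elimination (vinylic substitution) of the soft stannyl anion at C2 with methoxide as leaving group is the stannyl counterpart of the carbanion substitutions known for 2-methoxy-4-pyranones and of stannyl-anion substitutions on β-hetero-substituted enones.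

Step 5
Reactants: 8 acrolein
Product: 10 2-bromoprop-2-enal, via 2,3-dibromopropanal 9 (not isolated)
Conditions: Br2, CH2Cl2, −78 °C; then Et3N, −78 °C → rt; used freshly
Reagents that add atoms: bromine, BrBr
Why: Bromine addition to the enal followed by amine-mediated E2 loss of HBr (removal of the acidic α-hydrogen) is the standard preparation of 2-bromoacrolein.

Step 6
Reactants: 11 (S)-4-benzyl-3-propanoyl-1,3-oxazolidin-2-one, 10 2-bromoprop-2-enal
Product: 13 (S)-4-benzyl-3-[(2S,3S)-4-bromo-3-hydroxy-2-methylpent-4-enoyl]-1,3-oxazolidin-2-one, via dibutylboron (Z)-enolate of the imide 12 (not isolated)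
Conditions: Bu2BOTf, i-Pr2NEt, CH2Cl2, 0 °C; then 10, −78 → 0 °C; pH 7 buffer, MeOH, H2O2
Reagents that add atoms: none
Why: Evans syn-aldol reaction: the (Z)-boron enolate should react through a Zimmerman–Traxler chair on the face opposite the benzyl group of the (S)-auxiliary, which fixes both new stereocentres as (2S,3S) (syn).

Step 7
Reactants: 13 (S)-4-benzyl-3-[(2S,3S)-4-bromo-3-hydroxy-2-methylpent-4-enoyl]-1,3-oxazolidin-2-one
Product: 14 (2S,3S)-4-bromo-3-hydroxy-N-methoxy-N,2-dimethylpent-4-enamide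
Conditions: MeNH(OMe)·HCl, AlMe3, CH2Cl2, −20 °C → rt; aq. Rochelle salt
Reagents that add atoms: N,O-dimethylhydroxylamine hydrochloride, CNOC.Cl
Why: Aluminium amide transamidation of the N-acyl oxazolidinone (Weinreb amide formation, assisted by the free β-hydroxyl) should proceed without touching the α-stereocentre.

Step 8
Reactants: 14 (2S,3S)-4-bromo-3-hydroxy-N-methoxy-N,2-dimethylpent-4-enamide
Product: 15 (2S,3S)-4-bromo-3-[(tert-butyldimethylsilyl)oxy]-N-methoxy-N,2-dimethylpent-4-enamide
Conditions: TBSOTf, 2,6-lutidine, CH2Cl2, −78 → 0 °C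
Reagents that add atoms: tert-butyldimethylsilyl trifluoromethanesulfonate, CC(C)(C)[Si](C)(C)OS(=O)(=O)C(F)(F)F
Why: Silylation of the secondary alcohol with a silyl triflate and a hindered pyridine base blocks retro-aldol and O-cyclisation pathways in the next two steps.

Step 9
Reactants: 15 (2S,3S)-4-bromo-3-[(tert-butyldimethylsilyl)oxy]-N-methoxy-N,2-dimethylpent-4-enamide, 16 4-methylheptane-3,5-dione
Product: 18 (8S,9S)-10-bromo-9-[(tert-butyldimethylsilyl)oxy]-4,6,8-trimethylundec-10-ene-3,5,7-trione, via dilithium dianion of 4-methylheptane-3,5-dione 17 (not isolated)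
Conditions: 16, LDA (2 equiv per 16), THF, −78 → 0 °C; then 15, −78 → −20 °C; aq. NH4Cl
Reagents that add atoms: none
Why: Claisen-type acylation of the 1,3-diketone dianion at its terminal carbanion by the Weinreb amide; the chelated tetrahedral intermediate persists until quench, so neither over-addition nor enolisation next to the new ketone should occur.

Step 10
Reactants: 18 (8S,9S)-10-bromo-9-[(tert-butyldimethylsilyl)oxy]-4,6,8-trimethylundec-10-ene-3,5,7-trione
Product: 19 2-[(2S,3S)-4-bromo-3-[(tert-butyldimethylsilyl)oxy]pent-4-en-2-yl]-6-ethyl-3,5-dimethyl-4H-pyran-4-one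
Conditions: Ph3P, CCl4, THF, rt
Reagents that add atoms: none
Why: Cyclodehydration of the 1,3,5-triketone (Appel-type activation of one enol oxygen, attack of the distal enol oxygen, loss of the activated oxygen) is an established mild closure of polypropionate triketones to 4-pyranones that leaves an adjacent stereocentre and silyl ethers intact.

Step 11
Reactants: 7 3,5-dimethyl-6-pentyl-2-(tributylstannyl)-4H-pyran-4-one, 19 2-[(2S,3S)-4-bromo-3-[(tert-butyldimethylsilyl)oxy]pent-4-en-2-yl]-6-ethyl-3,5-dimethyl-4H-pyran-4-one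
Product: 20 2-[(3S,4S)-3-[(tert-butyldimethylsilyl)oxy]-4-(6-ethyl-3,5-dimethyl-4-oxo-4H-pyran-2-yl)pent-1-en-2-yl]-3,5-dimethyl-6-pentyl-4H-pyran-4-one
Conditions: Pd2(dba)3 (cat.), AsPh3, CuI (cat.), NMP, 50 °C
Reagents that add atoms: none
Why: Stille coupling: oxidative addition of Pd(0) into the vinylic C–Br bond of 19, copper(I)-assisted transfer of the pyranon-2-yl group from tin and reductive elimination create the bond between pyranone C2 and the alkene carbon that becomes the CH(CH3) centre. The closest precedents are copper-accelerated Stille couplings of α-alkoxyvinyl and β-stannyl enone stannanes with 1,1-disubstituted vinyl bromides. No ring is closed and no stereocentre is formed in this step. The carbon is joined at the sp2 level on purpose: once the ketone is present this centre is α to C=O and bonded to pyranone C2, and it would not survive basic or Lewis-acidic bond formation. The step needs transfer of the sp2 pyranonyl group rather than butyl, which the alkenyl, α-oxygen-substituted tin–carbon bond secures. It must also leave the (2S,3S) centres and the silyl ether alone, which the neutral, base-free conditions and the non-ionisable vinylic C–Br bond secure.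

Step 12
Reactants: 20 2-[(3S,4S)-3-[(tert-butyldimethylsilyl)oxy]-4-(6-ethyl-3,5-dimethyl-4-oxo-4H-pyran-2-yl)pent-1-en-2-yl]-3,5-dimethyl-6-pentyl-4H-pyran-4-one
Product: 21 2-[(3S,4S)-4-(6-ethyl-3,5-dimethyl-4-oxo-4H-pyran-2-yl)-3-hydroxypent-1-en-2-yl]-3,5-dimethyl-6-pentyl-4H-pyran-4-one
Conditions: HF·pyridine, pyridine, THF, 0 °C → rt
Reagents that add atoms: none
Why: Fluoride cleavage of the secondary silyl ether under pyridine-buffered conditions frees the hydroxyl needed as directing group without base-induced elimination of the vinylogous aldol motif.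

Step 13
Reactants: 21 2-[(3S,4S)-4-(6-ethyl-3,5-dimethyl-4-oxo-4H-pyran-2-yl)-3-hydroxypent-1-en-2-yl]-3,5-dimethyl-6-pentyl-4H-pyran-4-one
Product: 22 2-ethyl-6-[(2S,3S,4S)-3-hydroxy-4-(3,5-dimethyl-4-oxo-6-pentyl-4H-pyran-2-yl)pentan-2-yl]-3,5-dimethyl-4H-pyran-4-one
Conditions: [Rh(nbd)(dppb)]BF4 (cat.), H2 (60 bar), CH2Cl2, rt
Reagents that add atoms: none
Why: Hydroxyl-directed homogeneous hydrogenation: the cationic rhodium catalyst binds the carbinol oxygen and should deliver H2 to the alkene face of the conformer that keeps the CH(CH3)-pyranone substituent away from the pentyl pyranone (A(1,2) strain), giving the anti CH3/OH relationship, i.e. the new (S) centre, while high pressure suppresses alkene isomerisation.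

Step 14
Reactants: 22 2-ethyl-6-[(2S,3S,4S)-3-hydroxy-4-(3,5-dimethyl-4-oxo-6-pentyl-4H-pyran-2-yl)pentan-2-yl]-3,5-dimethyl-4H-pyran-4-one
Product: 23 2-ethyl-6-[(2R,4R)-4-(3,5-dimethyl-4-oxo-6-pentyl-4H-pyran-2-yl)-3-oxopentan-2-yl]-3,5-dimethyl-4H-pyran-4-one (target)
Conditions: Dess–Martin periodinane, NaHCO3, CH2Cl2, 0 °C; neutral work-up
Reagents that add atoms: none
Why: Dess–Martin oxidation under buffered, non-basic conditions forms the ketone last, so the two enolisable α-stereocentres meet only neutral conditions; the syn,anti triad gives the (R,R) ketone (the descriptors change from S to R only because the carbonyl carbon gains priority).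

Compound list
1 | ethyl 2-methyl-3-oxopentanoate (racemic) | CCC(=O)C(C)C(=O)OCC | starting material
2 | methyl hexanoate | CCCCCC(=O)OC | starting material
3 | dilithium dianion (1,3-dienolate) of ethyl 2-methyl-3-oxopentanoate | [Li+].[Li+].CC=C([O-])C(C)=C([O-])OCC | intermediate
4 | ethyl 2,4-dimethyl-3,5-dioxodecanoate (stereoisomer and enol mixture) | CCCCCC(=O)C(C)C(=O)C(C)C(=O)OCC | intermediate
5 | 4-hydroxy-3,5-dimethyl-6-pentyl-2H-pyran-2-one | CCCCCc1oc(=O)c(C)c(O)c1C | intermediate
6 | 2-methoxy-3,5-dimethyl-6-pentyl-4H-pyran-4-one | CCCCCc1oc(OC)c(C)c(=O)c1C | intermediate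
7 | 3,5-dimethyl-6-pentyl-2-(tributylstannyl)-4H-pyran-4-one | CCCCCc1oc([Sn](CCCC)(CCCC)CCCC)c(C)c(=O)c1C | intermediate
8 | acrolein (prop-2-enal) | C=CC=O | starting material
9 | 2,3-dibromopropanal (racemic) | O=CC(Br)CBr | intermediate
10 | 2-bromoprop-2-enal (2-bromoacrolein) | C=C(Br)C=O | intermediate
11 | (S)-4-benzyl-3-propanoyl-1,3-oxazolidin-2-one | CCC(=O)N1[C@@H](Cc2ccccc2)COC1=O | starting material
12 | dibutylboron (Z)-enolate of imide 11 | C/C=C(\OB(CCCC)CCCC)N1[C@@H](Cc2ccccc2)COC1=O | intermediate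
13 | (S)-4-benzyl-3-[(2S,3S)-4-bromo-3-hydroxy-2-methylpent-4-enoyl]-1,3-oxazolidin-2-one (syn aldol) | C=C(Br)[C@@H](O)[C@H](C)C(=O)N1[C@@H](Cc2ccccc2)COC1=O | intermediate
14 | (2S,3S)-4-bromo-3-hydroxy-N-methoxy-N,2-dimethylpent-4-enamide | C=C(Br)[C@@H](O)[C@H](C)C(=O)N(C)OC | intermediate
15 | (2S,3S)-4-bromo-3-[(tert-butyldimethylsilyl)oxy]-N-methoxy-N,2-dimethylpent-4-enamide | C=C(Br)[C@@H](O[Si](C)(C)C(C)(C)C)[C@H](C)C(=O)N(C)OC | intermediate
16 | 4-methylheptane-3,5-dione | CCC(=O)C(C)C(=O)CC | starting material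
17 | dilithium dianion (1,3-dienolate) of 4-methylheptane-3,5-dione | [Li+].[Li+].CC=C([O-])C(C)=C([O-])CC | intermediate
18 | (8S,9S)-10-bromo-9-[(tert-butyldimethylsilyl)oxy]-4,6,8-trimethylundec-10-ene-3,5,7-trione (C4/C6 epimers and enols) | C=C(Br)[C@@H](O[Si](C)(C)C(C)(C)C)[C@H](C)C(=O)C(C)C(=O)C(C)C(=O)CC | intermediate
19 | 2-[(2S,3S)-4-bromo-3-[(tert-butyldimethylsilyl)oxy]pent-4-en-2-yl]-6-ethyl-3,5-dimethyl-4H-pyran-4-one | C=C(Br)[C@@H](O[Si](C)(C)C(C)(C)C)[C@H](C)c1oc(CC)c(C)c(=O)c1C | intermediate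
20 | 2-[(3S,4S)-3-[(tert-butyldimethylsilyl)oxy]-4-(6-ethyl-3,5-dimethyl-4-oxo-4H-pyran-2-yl)pent-1-en-2-yl]-3,5-dimethyl-6-pentyl-4H-pyran-4-one | CCCCCc1oc(C(=C)[C@@H](O[Si](C)(C)C(C)(C)C)[C@H](C)c2oc(CC)c(C)c(=O)c2C)c(C)c(=O)c1C | intermediate
21 | 2-[(3S,4S)-4-(6-ethyl-3,5-dimethyl-4-oxo-4H-pyran-2-yl)-3-hydroxypent-1-en-2-yl]-3,5-dimethyl-6-pentyl-4H-pyran-4-one | CCCCCc1oc(C(=C)[C@@H](O)[C@H](C)c2oc(CC)c(C)c(=O)c2C)c(C)c(=O)c1C | intermediate
22 | 2-ethyl-6-[(2S,3S,4S)-3-hydroxy-4-(3,5-dimethyl-4-oxo-6-pentyl-4H-pyran-2-yl)pentan-2-yl]-3,5-dimethyl-4H-pyran-4-one (OH syn to the CH3 on the ethyl-pyranone side, anti to the CH3 on the pentyl-pyranone side) | CCCCCc1oc([C@@H](C)[C@@H](O)[C@H](C)c2oc(CC)c(C)c(=O)c2C)c(C)c(=O)c1C | intermediate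
23 | 2-ethyl-6-[(2R,4R)-4-(3,5-dimethyl-4-oxo-6-pentyl-4H-pyran-2-yl)-3-oxopentan-2-yl]-3,5-dimethyl-4H-pyran-4-one | CCCCCc1oc([C@@H](C)C(=O)[C@H](C)c2oc(CC)c(C)c(=O)c2C)c(C)c(=O)c1C | target

Total step count: 14. Longest linear sequence: 10 steps (steps 5 to 14, from acrolein).

Steps most likely to fail

Step 11 (key step). Both partners are hindered and the stannane is electron-poor, so transmetalation may be too slow and protodestannylation or homocoupling may take over. The fallback reverses the polarity of the union. Stannane 7 would be iododestannylated (I2, CH2Cl2, 0 °C) to 2-iodo-3,5-dimethyl-6-pentyl-4H-pyran-4-one F1. Vinyl bromide 19 would be converted by Miyaura borylation (B2pin2, PdCl2(dppf), KOAc, dioxane, 80 °C) into 2-[(2S,3S)-3-[(tert-butyldimethylsilyl)oxy]-4-(4,4,5,5-tetramethyl-1,3,2-dioxaborolan-2-yl)pent-4-en-2-yl]-6-ethyl-3,5-dimethyl-4H-pyran-4-one F2. Suzuki–Miyaura coupling of F1 and F2 (PdCl2(dppf), K3PO4, THF with minimal water, 50 °C) would rejoin the route at 20.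

Step 4. The stannyl anion may attack the C4 carbonyl, open the ring or act as an electron donor instead of substituting the methoxy group, and the product may lose tin on isolation. The fallback sets out from 6 and uses a softer, non-basic nucleophile in the same addition–elimination: sodium methanethiolate (THF, 0 °C) would give 3,5-dimethyl-2-(methylsulfanyl)-6-pentyl-4H-pyran-4-one F3. Vinyl bromide 19 would be stannylated (hexamethylditin, Pd(PPh3)4, toluene, 90 °C) to 2-[(2S,3S)-3-[(tert-butyldimethylsilyl)oxy]-4-(trimethylstannyl)pent-4-en-2-yl]-6-ethyl-3,5-dimethyl-4H-pyran-4-one F4. Liebeskind–Srogl coupling of F3 and F4 (Pd(PPh3)4, copper(I) thiophene-2-carboxylate, THF, 50 °C) would return to the route at 20, bypassing 7.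

Step 9. The dianion may act as a base toward the amide α-position (loss of configuration, β-elimination of silanolate) or may not add to the hindered amide. The fallback sets out from 15: reduction with DIBAL-H (THF, −78 °C) would give (2S,3S)-4-bromo-3-[(tert-butyldimethylsilyl)oxy]-2-methylpent-4-enal F5. Aldol addition of dianion 17 to F5 (THF, −78 °C) would give 10-bromo-9-[(tert-butyldimethylsilyl)oxy]-7-hydroxy-4,6,8-trimethylundec-10-ene-3,5-dione F6 (C7 epimers, the two centres from 15 retained). Dess–Martin oxidation of F6 would return to the route at triketone 18.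

Further compounds
F1 | step 11 | 2-iodo-3,5-dimethyl-6-pentyl-4H-pyran-4-one | CCCCCc1oc(I)c(C)c(=O)c1C
F2 | step 11 | 2-[(2S,3S)-3-[(tert-butyldimethylsilyl)oxy]-4-(4,4,5,5-tetramethyl-1,3,2-dioxaborolan-2-yl)pent-4-en-2-yl]-6-ethyl-3,5-dimethyl-4H-pyran-4-one | C=C(B1OC(C)(C)C(C)(C)O1)[C@@H](O[Si](C)(C)C(C)(C)C)[C@H](C)c1oc(CC)c(C)c(=O)c1C
F3 | step 4 | 3,5-dimethyl-2-(methylsulfanyl)-6-pentyl-4H-pyran-4-one | CCCCCc1oc(SC)c(C)c(=O)c1C
F4 | step 4 | 2-[(2S,3S)-3-[(tert-butyldimethylsilyl)oxy]-4-(trimethylstannyl)pent-4-en-2-yl]-6-ethyl-3,5-dimethyl-4H-pyran-4-one | C=C([Sn](C)(C)C)[C@@H](O[Si](C)(C)C(C)(C)C)[C@H](C)c1oc(CC)c(C)c(=O)c1C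
F5 | step 9 | (2S,3S)-4-bromo-3-[(tert-butyldimethylsilyl)oxy]-2-methylpent-4-enal | C=C(Br)[C@@H](O[Si](C)(C)C(C)(C)C)[C@H](C)C=O
F6 | step 9 | 10-bromo-9-[(tert-butyldimethylsilyl)oxy]-7-hydroxy-4,6,8-trimethylundec-10-ene-3,5-dione (C7 epimers) | C=C(Br)[C@@H](O[Si](C)(C)C(C)(C)C)[C@H](C)C(O)C(C)C(=O)C(C)C(=O)CC
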